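**Strategy.** Ring A is disconnected across C4a–C8a and C5–C6. A thermal cyclobutenone–ynol ether benzannulation should assemble this phloroglucinol ring in one operation and deliver its three oxygens already differentiated around C4a. The cyclobutenone carbonyl becomes the free phenol at C8a (future O1), the ynol ether oxygen becomes the C5 methoxy group, and the enol ether oxygen of the cyclobutenone becomes the protected C7 hydroxyl. The precursors are 3-(methoxymethoxy)cyclobut-2-en-1-one and a methyl ynol ether that carries the silylated C4 carbinol and the MOM-protected, prenylated ring B benzyl unit. Desilylation, oxidation, one-carbon closure of ring C and a single acidic deprotection complete glisoflavone.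

Key step: step 9

Remark: the C7 oxygen is carried as a methoxymethyl ether, so that one mild acid step frees all three phenols and no oxidative or strongly acidic operation is needed next to the prenyl group.
Remark: cyclobutane-1,3-dione 13 is assumed to be a purchased compound; the known hydrolysis of 3-ethoxycyclobut-2-en-1-one would supply it otherwise.
Remark: compounds 11, 12, 19 and 20 are racemic at the carbinol carbon, which becomes the C4 carbonyl in step 11; the target has no stereocentre.

**Step 1**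
Reactants: 1 3-bromo-4,5-dihydroxybenzaldehyde
Product: 2 3-bromo-4,5-bis(methoxymethoxy)benzaldehyde
Conditions: MOMCl, iPr2NEt, CH2Cl2, 0 °C to rt
Reagents that add atoms: chloromethyl methyl ether, COCCl
Why: Both catechol hydroxyls are alkylated by the reactive chloromethyl ether under amine base (phenol O-alkylation, acetal protection).

**Step 2**
Reactants: 2 3-bromo-4,5-bis(methoxymethoxy)benzaldehyde
Product: 3 1-bromo-5-ethenyl-2,3-bis(methoxymethoxy)benzene
Conditions: Ph3PCH3Br, KOtBu, THF, 0 °C to rt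
Reagents that add atoms: methyltriphenylphosphonium bromide, C[P+](c1ccccc1)(c1ccccc1)c1ccccc1.[Br-]
Why: Wittig methylenation of a non-enolisable aryl aldehyde should be clean, and the aryl bromide and acetals are inert to the ylide.

**Step 3**
Reactants: 3 1-bromo-5-ethenyl-2,3-bis(methoxymethoxy)benzene
Product: 5 2-[3-bromo-4,5-bis(methoxymethoxy)phenyl]ethan-1-ol, via alkylborane 4 (not isolated)
Conditions: 9-BBN, THF, 0 °C to rt; then aq NaOH, H2O2, 0 °C
Reagents that add atoms: hydrogen peroxide, OO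
Why: Anti-Markovnikov hydroboration of the styrene with the bulky dialkylborane followed by oxidative C–B cleavage gives the primary alcohol (hydroboration–oxidation), and no second alkene is present at this stage.

**Step 4**
Reactants: 5 2-[3-bromo-4,5-bis(methoxymethoxy)phenyl]ethan-1-ol; 6 4,4,5,5-tetramethyl-2-(3-methylbut-2-en-1-yl)-1,3,2-dioxaborolane
Product: 7 2-[3,4-bis(methoxymethoxy)-5-(3-methylbut-2-en-1-yl)phenyl]ethan-1-ol
Conditions: 6 (1.5 equiv), PdCl2(IPent)(3-chloropyridine) (2 mol %; IPent = 1,3-bis[2,6-di(pentan-3-yl)phenyl]imidazol-2-ylidene), aq KOH, THF, 65 °C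
Reagents that add atoms: 4,4,5,5-tetramethyl-2-(3-methylbut-2-en-1-yl)-1,3,2-dioxaborolane (reactant 6), CC(C)=CCB1OC(C)(C)C(C)(C)O1
Why: Suzuki–Miyaura coupling of an aryl bromide with the prenylboronate, in which the bulky carbene ligand on palladium should direct reductive elimination to the unsubstituted allyl terminus and so give the linear prenyl arene; the free primary alcohol and the acetals tolerate aqueous base.

**Step 5**
Reactants: 7 2-[3,4-bis(methoxymethoxy)-5-(3-methylbut-2-en-1-yl)phenyl]ethan-1-ol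
Product: 8 [3,4-bis(methoxymethoxy)-5-(3-methylbut-2-en-1-yl)phenyl]acetaldehyde
Conditions: Dess–Martin periodinane, NaHCO3, CH2Cl2, 0 °C to rt; used without storage
Reagents that add atoms: none
Why: Buffered Dess–Martin oxidation converts the primary alcohol into the aldehyde under neutral conditions that spare the trisubstituted alkene and the acetals.

**Step 6**
Reactants: 8 [3,4-bis(methoxymethoxy)-5-(3-methylbut-2-en-1-yl)phenyl]acetaldehyde; 9 2-chloro-1,1-dimethoxyethane (chloroacetaldehyde dimethyl acetal)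
Product: 11 racemic 1-[3,4-bis(methoxymethoxy)-5-(3-methylbut-2-en-1-yl)phenyl]-4-methoxybut-3-yn-2-ol, via lithium methoxyacetylide 10 (not isolated)
Conditions: 9, LiNEt2 (3 equiv, from n-BuLi and Et2NH), THF, 0 °C; then 8, −78 °C; aq NaHCO3 quench; Et3N-deactivated silica
Reagents that add atoms: 2-chloro-1,1-dimethoxyethane (reactant 9), COC(OC)CCl
Why: Twofold elimination (MeOH, HCl) and deprotonation of the acetal give the lithium alkoxyacetylide, which should add to the aldehyde carbonyl at low temperature faster than it enolises it (acetylide 1,2-addition); the new carbinol centre forms without control and is erased by oxidation in step 11.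

**Step 7**
Reactants: 11 racemic 1-[3,4-bis(methoxymethoxy)-5-(3-methylbut-2-en-1-yl)phenyl]-4-methoxybut-3-yn-2-ol
Product: 12 racemic tert-butyl({1-[3,4-bis(methoxymethoxy)-5-(3-methylbut-2-en-1-yl)phenyl]-4-methoxybut-3-yn-2-yl}oxy)dimethylsilane
Conditions: TBSCl, imidazole, DMF, 0 °C to rt
Reagents that add atoms: tert-butyldimethylsilyl chloride, CC(C)(C)[Si](C)(C)Cl
Why: Silylation of the secondary propargylic alcohol under basic conditions blocks the acid-triggered rearrangement of the hydroxy ynol ether and leaves the ynol ether untouched.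

**Step 8**
Reactants: 13 cyclobutane-1,3-dione
Product: 14 3-(methoxymethoxy)cyclobut-2-en-1-one
Conditions: MOMCl, iPr2NEt, CH2Cl2, −20 to 0 °C; rapid filtration through Et3N-deactivated silica
Reagents that add atoms: chloromethyl methyl ether, COCCl
Why: The strongly acidic enol form of the dione is deprotonated by the amine and the delocalised enolate should be alkylated on oxygen by the hard oxocarbenium-type electrophile (O-alkylation of a 1,3-dione to a vinylogous ester).

**Step 9**
Reactants: 12 racemic tert-butyl({1-[3,4-bis(methoxymethoxy)-5-(3-methylbut-2-en-1-yl)phenyl]-4-methoxybut-3-yn-2-yl}oxy)dimethylsilane; 14 3-(methoxymethoxy)cyclobut-2-en-1-one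
Product: 19 racemic 2-{1-[(tert-butyldimethylsilyl)oxy]-2-[3,4-bis(methoxymethoxy)-5-(3-methylbut-2-en-1-yl)phenyl]ethyl}-3-methoxy-5-(methoxymethoxy)phenol, via vinylketene 15 (not isolated), via vinylcyclobutenone 16 (not isolated), via dienylketene 17 (not isolated), via cyclohexadienone 18 (not isolated)
Conditions: 14 (2 equiv), PhMe, 80 to 110 °C, sealed tube; then K2CO3, MeOH, rt
Reagents that add atoms: none
Why: Heating opens 14 by 4π electrocyclic cleavage of its C1–C4 bond to the 3-(methoxymethoxy)vinylketene 15, whose ketene carbonyl carbon is attacked by the nucleophilic alkyne carbon of 12 remote from the methoxy group in a polar [2+2] cycloaddition that gives 16. Conrotatory 4π opening of 16 delivers dienylketene 17, which closes ring A by 6π electrocyclisation (the C8a–C8 bond re-joins the former cyclobutenone carbons) to dienone 18, and enolisation gives phenol 19, so the net new skeletal bonds are C4a–C8a and C5–C6. This is the Danheiser cyclobutenone–ynol ether benzannulation, here with a 3-alkoxycyclobutenone as the less common partner. No stereocentre is created, and the racemic silyloxy carbon is a spectator. The required regiochemistry (methoxy carbon next to the C4a side chain and meta to the new phenol, acetal oxygen para to the side chain) follows from the polarisation of the ynol ether in the ketene [2+2] step. The methyl ynol ether has no β-hydrogen for retro-ene loss of an alkene, the prenyl alkene is far less nucleophilic than the ynol ether, and the methanolic K2CO3 treatment returns any phenol acylated by surplus vinylketene.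

**Step 10**
Reactants: 19 racemic 2-{1-[(tert-butyldimethylsilyl)oxy]-2-[3,4-bis(methoxymethoxy)-5-(3-methylbut-2-en-1-yl)phenyl]ethyl}-3-methoxy-5-(methoxymethoxy)phenol
Product: 20 racemic 2-{2-[3,4-bis(methoxymethoxy)-5-(3-methylbut-2-en-1-yl)phenyl]-1-hydroxyethyl}-3-methoxy-5-(methoxymethoxy)phenol
Conditions: TBAF, THF, 0 °C; pH 7 buffer work-up; crude material used directly
Reagents that add atoms: none
Why: Fluoride cleaves the Si–O bond of the secondary silyl ether, while aryl methoxymethyl ethers, the methyl ether and the prenyl group are inert (fluoride desilylation).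

**Step 11**
Reactants: 20 racemic 2-{2-[3,4-bis(methoxymethoxy)-5-(3-methylbut-2-en-1-yl)phenyl]-1-hydroxyethyl}-3-methoxy-5-(methoxymethoxy)phenol
Product: 21 2-[3,4-bis(methoxymethoxy)-5-(3-methylbut-2-en-1-yl)phenyl]-1-[2-hydroxy-6-methoxy-4-(methoxymethoxy)phenyl]ethan-1-one
Conditions: activated MnO2 (excess), CH2Cl2, rt
Reagents that add atoms: none
Why: MnO2 oxidises the electron-rich benzylic alcohol selectively to the ketone, which is stabilised by hydrogen bonding to the ortho phenol, and should leave the phenol and the alkene untouched (benzylic alcohol oxidation).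

**Step 12**
Reactants: 21 2-[3,4-bis(methoxymethoxy)-5-(3-methylbut-2-en-1-yl)phenyl]-1-[2-hydroxy-6-methoxy-4-(methoxymethoxy)phenyl]ethan-1-one
Product: 23 3-[3,4-bis(methoxymethoxy)-5-(3-methylbut-2-en-1-yl)phenyl]-5-methoxy-7-(methoxymethoxy)-4H-chromen-4-one, via enaminone 22 (not isolated)
Conditions: Me2NCH(OMe)2, PhMe, 90 °C
Reagents that add atoms: N,N-dimethylformamide dimethyl acetal, COC(OC)N(C)C
Why: The activated methylene of the deoxybenzoin condenses with the amide acetal to an enaminone, and the ortho phenol then adds to it and expels dimethylamine to close the pyranone (deoxybenzoin route to isoflavones).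

**Step 13**
Reactants: 23 3-[3,4-bis(methoxymethoxy)-5-(3-methylbut-2-en-1-yl)phenyl]-5-methoxy-7-(methoxymethoxy)-4H-chromen-4-one
Product: 24 glisoflavone
Conditions: HCl (2 M aq), MeOH, rt to 40 °C, reaction stopped at full conversion
Reagents that add atoms: none
Why: Dilute methanolic acid exchanges the three aryl methoxymethyl acetals to dimethoxymethane much faster than it protonates the trisubstituted prenyl alkene, so the three phenols are freed without chroman formation and the C5 methyl ether stays (acetal cleavage).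

**Compound list**
1 | 3-bromo-4,5-dihydroxybenzaldehyde | O=Cc1cc(O)c(O)c(Br)c1 | starting material
2 | 3-bromo-4,5-bis(methoxymethoxy)benzaldehyde | O=Cc1cc(OCOC)c(OCOC)c(Br)c1 | intermediate
3 | 1-bromo-5-ethenyl-2,3-bis(methoxymethoxy)benzene | C=Cc1cc(OCOC)c(OCOC)c(Br)c1 | intermediate
4 | 9-{2-[3-bromo-4,5-bis(methoxymethoxy)phenyl]ethyl}-9-borabicyclo[3.3.1]nonane (not isolated) | COCOc1cc(CCB2C3CCCC2CCC3)cc(Br)c1OCOC | intermediate
5 | 2-[3-bromo-4,5-bis(methoxymethoxy)phenyl]ethan-1-ol | OCCc1cc(OCOC)c(OCOC)c(Br)c1 | intermediate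
6 | 4,4,5,5-tetramethyl-2-(3-methylbut-2-en-1-yl)-1,3,2-dioxaborolane (prenylboronic acid pinacol ester) | CC(C)=CCB1OC(C)(C)C(C)(C)O1 | starting material
7 | 2-[3,4-bis(methoxymethoxy)-5-(3-methylbut-2-en-1-yl)phenyl]ethan-1-ol | OCCc1cc(OCOC)c(OCOC)c(CC=C(C)C)c1 | intermediate
8 | [3,4-bis(methoxymethoxy)-5-(3-methylbut-2-en-1-yl)phenyl]acetaldehyde | O=CCc1cc(OCOC)c(OCOC)c(CC=C(C)C)c1 | intermediate
9 | 2-chloro-1,1-dimethoxyethane (chloroacetaldehyde dimethyl acetal) | COC(OC)CCl | starting material
10 | lithium methoxyacetylide (not isolated) | [Li]C#COC | intermediate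
11 | racemic 1-[3,4-bis(methoxymethoxy)-5-(3-methylbut-2-en-1-yl)phenyl]-4-methoxybut-3-yn-2-ol | COC#CC(O)Cc1cc(OCOC)c(OCOC)c(CC=C(C)C)c1 | intermediate
12 | racemic tert-butyl({1-[3,4-bis(methoxymethoxy)-5-(3-methylbut-2-en-1-yl)phenyl]-4-methoxybut-3-yn-2-yl}oxy)dimethylsilane | COC#CC(O[Si](C)(C)C(C)(C)C)Cc1cc(OCOC)c(OCOC)c(CC=C(C)C)c1 | intermediate
13 | cyclobutane-1,3-dione | O=C1CC(=O)C1 | starting material
14 | 3-(methoxymethoxy)cyclobut-2-en-1-one | O=C1C=C(OCOC)C1 | intermediate
15 | 3-(methoxymethoxy)buta-1,3-dien-1-one (vinylketene, not isolated) | C=C(OCOC)C=C=O | intermediate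
16 | 2-{1-[(tert-butyldimethylsilyl)oxy]-2-[3,4-bis(methoxymethoxy)-5-(3-methylbut-2-en-1-yl)phenyl]ethyl}-3-methoxy-4-[1-(methoxymethoxy)ethenyl]cyclobut-2-en-1-one (mixture of racemic diastereomers, not isolated) | C=C(OCOC)C1C(OC)=C(C(O[Si](C)(C)C(C)(C)C)Cc2cc(OCOC)c(OCOC)c(CC=C(C)C)c2)C1=O | intermediate
17 | racemic (3E)-2-{1-[(tert-butyldimethylsilyl)oxy]-2-[3,4-bis(methoxymethoxy)-5-(3-methylbut-2-en-1-yl)phenyl]ethyl}-3-methoxy-5-(methoxymethoxy)hexa-1,3,5-trien-1-one (ketene and vinyl group cis, not isolated) | C=C(OCOC)/C=C(\C(=C=O)C(O[Si](C)(C)C(C)(C)C)Cc1cc(OCOC)c(OCOC)c(CC=C(C)C)c1)OC | intermediate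
18 | racemic 2-{1-[(tert-butyldimethylsilyl)oxy]-2-[3,4-bis(methoxymethoxy)-5-(3-methylbut-2-en-1-yl)phenyl]ethyl}-3-methoxy-5-(methoxymethoxy)cyclohexa-2,4-dien-1-one (not isolated) | O=C1CC(OCOC)=CC(OC)=C1C(O[Si](C)(C)C(C)(C)C)Cc1cc(OCOC)c(OCOC)c(CC=C(C)C)c1 | intermediate
19 | racemic 2-{1-[(tert-butyldimethylsilyl)oxy]-2-[3,4-bis(methoxymethoxy)-5-(3-methylbut-2-en-1-yl)phenyl]ethyl}-3-methoxy-5-(methoxymethoxy)phenol | COc1cc(OCOC)cc(O)c1C(O[Si](C)(C)C(C)(C)C)Cc1cc(OCOC)c(OCOC)c(CC=C(C)C)c1 | intermediate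
20 | racemic 2-{2-[3,4-bis(methoxymethoxy)-5-(3-methylbut-2-en-1-yl)phenyl]-1-hydroxyethyl}-3-methoxy-5-(methoxymethoxy)phenol | COc1cc(OCOC)cc(O)c1C(O)Cc1cc(OCOC)c(OCOC)c(CC=C(C)C)c1 | intermediate
21 | 2-[3,4-bis(methoxymethoxy)-5-(3-methylbut-2-en-1-yl)phenyl]-1-[2-hydroxy-6-methoxy-4-(methoxymethoxy)phenyl]ethan-1-one | COc1cc(OCOC)cc(O)c1C(=O)Cc1cc(OCOC)c(OCOC)c(CC=C(C)C)c1 | intermediate
22 | 2-[3,4-bis(methoxymethoxy)-5-(3-methylbut-2-en-1-yl)phenyl]-3-(dimethylamino)-1-[2-hydroxy-6-methoxy-4-(methoxymethoxy)phenyl]prop-2-en-1-one (alkene geometry not defined, not isolated) | CN(C)C=C(c1cc(OCOC)c(OCOC)c(CC=C(C)C)c1)C(=O)c1c(O)cc(OCOC)cc1OC | intermediate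
23 | 3-[3,4-bis(methoxymethoxy)-5-(3-methylbut-2-en-1-yl)phenyl]-5-methoxy-7-(methoxymethoxy)-4H-chromen-4-one | COc1cc(OCOC)cc2occ(-c3cc(OCOC)c(OCOC)c(CC=C(C)C)c3)c(=O)c12 | intermediate
24 | glisoflavone, 3-[3,4-dihydroxy-5-(3-methylbut-2-en-1-yl)phenyl]-7-hydroxy-5-methoxy-4H-chromen-4-one | COc1cc(O)cc2occ(-c3cc(O)c(O)c(CC=C(C)C)c3)c(=O)c12 | target

**Step count.** Total: 13 steps. Longest linear sequence: 12 steps (steps 1–7 and 9–13); step 8 is a one-step branch.

**Steps most likely to fail**

1. Step 9. The donor-stabilised cyclobutenone may open slowly, the vinylketene may oligomerise faster than it adds to the hindered ynol ether, or the product may lose silanol thermally through an ortho-quinone methide. The fallback replaces the benzannulation by a directed ortho-metalation; it sets out from aldehyde 8 and returns to the route at target 24. Commercial 5-methoxyresorcinol would be monosilylated (TIPSCl, imidazole, DMF) to 3-methoxy-5-[(triisopropylsilyl)oxy]phenol F1 and then protected (MOMCl, iPr2NEt) as [3-methoxy-5-(methoxymethoxy)phenoxy]tri(propan-2-yl)silane F2. n-BuLi in THF at 0 °C should lithiate only the position between the methoxy and the methoxymethoxy group, because both positions next to the bulky silyl ether are shielded. After transmetalation with CeCl3 the aryl metal would add to 8 at −78 °C to give racemic 2-[3,4-bis(methoxymethoxy)-5-(3-methylbut-2-en-1-yl)phenyl]-1-{2-methoxy-6-(methoxymethoxy)-4-[(triisopropylsilyl)oxy]phenyl}ethan-1-ol F3. Dess–Martin oxidation would give the corresponding ethan-1-one F4, and Me2NCH(OMe)2 the enaminone 2-[3,4-bis(methoxymethoxy)-5-(3-methylbut-2-en-1-yl)phenyl]-3-(dimethylamino)-1-{2-methoxy-6-(methoxymethoxy)-4-[(triisopropylsilyl)oxy]phenyl}prop-2-en-1-one F5. Dilute HCl in MeOH should remove the three acetals and close ring C to 7-O-(triisopropylsilyl)glisoflavone F6, and TBAF would then give 24.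

2. Step 6. The basic acetylide/amide mixture may enolise the arylacetaldehyde and cause self-aldol condensation, or the hydroxy ynol ether may rearrange to an unsaturated ester on contact with acid during isolation. The fallback replaces aldehyde addition by acylation and reduction; it sets out from 8 and returns at 11. Chlorite oxidation of 8 (NaClO2, NaH2PO4, 2-methyl-2-butene, t-BuOH/H2O) would give [3,4-bis(methoxymethoxy)-5-(3-methylbut-2-en-1-yl)phenyl]acetic acid F7. Coupling with N,O-dimethylhydroxylamine hydrochloride (EDC, N-methylmorpholine) would give the Weinreb amide 2-[3,4-bis(methoxymethoxy)-5-(3-methylbut-2-en-1-yl)phenyl]-N-methoxy-N-methylacetamide F8, whose α-protons are far less acidic than those of the aldehyde. Acetylide 10 would convert it into 1-[3,4-bis(methoxymethoxy)-5-(3-methylbut-2-en-1-yl)phenyl]-4-methoxybut-3-yn-2-one F9, and 1,2-reduction with DIBAL-H at −78 °C would give 11.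

3. Step 11. The electron-rich free phenol may be degraded oxidatively, or the diol may dehydrate through an ortho-quinone methide to a stilbene before or during oxidation. The fallback masks the phenol temporarily; it sets out from 19 and returns at 21. Allyl bromide and K2CO3 in acetone would give racemic {1-[2-(allyloxy)-6-methoxy-4-(methoxymethoxy)phenyl]-2-[3,4-bis(methoxymethoxy)-5-(3-methylbut-2-en-1-yl)phenyl]ethoxy}(tert-butyl)dimethylsilane F10. TBAF would give racemic 1-[2-(allyloxy)-6-methoxy-4-(methoxymethoxy)phenyl]-2-[3,4-bis(methoxymethoxy)-5-(3-methylbut-2-en-1-yl)phenyl]ethan-1-ol F11, which can no longer form a quinone methide. Dess–Martin oxidation would give 1-[2-(allyloxy)-6-methoxy-4-(methoxymethoxy)phenyl]-2-[3,4-bis(methoxymethoxy)-5-(3-methylbut-2-en-1-yl)phenyl]ethan-1-one F12, and allyl transfer to morpholine with catalytic Pd(PPh3)4 would release 21 without touching the prenyl group.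

**Further compounds**
F1 | step 9 | 3-methoxy-5-[(triisopropylsilyl)oxy]phenol | COc1cc(O)cc(O[Si](C(C)C)(C(C)C)C(C)C)c1
F2 | step 9 | [3-methoxy-5-(methoxymethoxy)phenoxy]tri(propan-2-yl)silane | COCOc1cc(OC)cc(O[Si](C(C)C)(C(C)C)C(C)C)c1
F3 | step 9 | racemic 2-[3,4-bis(methoxymethoxy)-5-(3-methylbut-2-en-1-yl)phenyl]-1-{2-methoxy-6-(methoxymethoxy)-4-[(triisopropylsilyl)oxy]phenyl}ethan-1-ol | COCOc1cc(O[Si](C(C)C)(C(C)C)C(C)C)cc(OC)c1C(O)Cc1cc(OCOC)c(OCOC)c(CC=C(C)C)c1
F4 | step 9 | 2-[3,4-bis(methoxymethoxy)-5-(3-methylbut-2-en-1-yl)phenyl]-1-{2-methoxy-6-(methoxymethoxy)-4-[(triisopropylsilyl)oxy]phenyl}ethan-1-one | COCOc1cc(O[Si](C(C)C)(C(C)C)C(C)C)cc(OC)c1C(=O)Cc1cc(OCOC)c(OCOC)c(CC=C(C)C)c1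
F5 | step 9 | 2-[3,4-bis(methoxymethoxy)-5-(3-methylbut-2-en-1-yl)phenyl]-3-(dimethylamino)-1-{2-methoxy-6-(methoxymethoxy)-4-[(triisopropylsilyl)oxy]phenyl}prop-2-en-1-one | CN(C)C=C(c1cc(OCOC)c(OCOC)c(CC=C(C)C)c1)C(=O)c1c(OC)cc(O[Si](C(C)C)(C(C)C)C(C)C)cc1OCOC
F6 | step 9 | 7-O-(triisopropylsilyl)glisoflavone | COc1cc(O[Si](C(C)C)(C(C)C)C(C)C)cc2occ(-c3cc(O)c(O)c(CC=C(C)C)c3)c(=O)c12
F7 | step 6 | [3,4-bis(methoxymethoxy)-5-(3-methylbut-2-en-1-yl)phenyl]acetic acid | OC(=O)Cc1cc(OCOC)c(OCOC)c(CC=C(C)C)c1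
F8 | step 6 | 2-[3,4-bis(methoxymethoxy)-5-(3-methylbut-2-en-1-yl)phenyl]-N-methoxy-N-methylacetamide | CON(C)C(=O)Cc1cc(OCOC)c(OCOC)c(CC=C(C)C)c1
F9 | step 6 | 1-[3,4-bis(methoxymethoxy)-5-(3-methylbut-2-en-1-yl)phenyl]-4-methoxybut-3-yn-2-one | COC#CC(=O)Cc1cc(OCOC)c(OCOC)c(CC=C(C)C)c1
F10 | step 11 | racemic {1-[2-(allyloxy)-6-methoxy-4-(methoxymethoxy)phenyl]-2-[3,4-bis(methoxymethoxy)-5-(3-methylbut-2-en-1-yl)phenyl]ethoxy}(tert-butyl)dimethylsilane | C=CCOc1cc(OCOC)cc(OC)c1C(O[Si](C)(C)C(C)(C)C)Cc1cc(OCOC)c(OCOC)c(CC=C(C)C)c1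
F11 | step 11 | racemic 1-[2-(allyloxy)-6-methoxy-4-(methoxymethoxy)phenyl]-2-[3,4-bis(methoxymethoxy)-5-(3-methylbut-2-en-1-yl)phenyl]ethan-1-ol | C=CCOc1cc(OCOC)cc(OC)c1C(O)Cc1cc(OCOC)c(OCOC)c(CC=C(C)C)c1
F12 | step 11 | 1-[2-(allyloxy)-6-methoxy-4-(methoxymethoxy)phenyl]-2-[3,4-bis(methoxymethoxy)-5-(3-methylbut-2-en-1-yl)phenyl]ethan-1-one | C=CCOc1cc(OCOC)cc(OC)c1C(=O)Cc1cc(OCOC)c(OCOC)c(CC=C(C)C)c1
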